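**Retrosynthetic overview**
1. The linoleate C–O bond is cut last: linoleic acid plus the primary hydroxyl of (2R)-3-methyl-2-[6-prenyl-1H-indol-3-yl]butane-1,3-diol, whose diol is carried as an acetonide.
2. Feature on which the strategy rests: the indole has hydrogen at C2 and carries the only stereocentre directly on C3, as a CH bearing CH2O and CMe2O. C2, C3 and the side chain therefore map onto an aldehyde OHC–CH2–CH(CH2O)(CMe2O) whose stereocentre is β to the carbonyl and cannot enolize.
3. The pyrrole ring of the indole, the only ring made in the route, is opened at N1–C2 (condensation) and C3–C3a (palladium-catalysed enamine arylation), giving 2-chloro-5-prenylaniline and the (R)-acetonide aldehyde.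
4. The aldehyde comes from an oxazolidinone-controlled hydroxymethylation of a pent-4-enoyl imide (sets the stereocentre); the acyl carbon becomes CMe2OH and the terminal alkene becomes CHO.
5. The aniline comes from 5-bromo-2-chloroaniline by bromide-selective Stille prenylation; the benzene ring is bought and the pyrrole ring is closed in step 8.

Key step: step 8

Assumption: pent-4-enoyl chloride (in place of the free acid) and tributyl(3-methylbut-2-enyl)stannane are taken as purchased; the target stereocentre is R, and the (S)-benzyl auxiliary delivers it because the electrophile enters the chelated Z-enolate anti to the benzyl group.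

**Route**

Step 1
Reactants: 1 (4S)-4-benzyl-1,3-oxazolidin-2-one; 2 pent-4-enoyl chloride
Product: 3 (4S)-4-benzyl-3-(pent-4-enoyl)-1,3-oxazolidin-2-one
Conditions: Et3N, DMAP (cat.), CH2Cl2, 0 °C to rt
Reagents that add atoms: none
Why: DMAP-catalysed N-acylation of the oxazolidinone by the acid chloride, with Et3N taking up HCl, is a standard way to make such imides and touches no stereocentre.

Step 2
Reactants: 3 (4S)-4-benzyl-3-(pent-4-enoyl)-1,3-oxazolidin-2-one
Product: 5 (4S)-4-benzyl-3-[(2R)-2-(hydroxymethyl)pent-4-enoyl]-1,3-oxazolidin-2-one, via trichlorotitanium enolate 4 (not isolated)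
Conditions: TiCl4, i-Pr2NEt, CH2Cl2, 0 °C; then 1,3,5-trioxane, TiCl4, 0 °C
Reagents that add atoms: 1,3,5-trioxane, C1OCOCO1 (one CH2O unit is transferred)
Why: In this titanium aldol of Evans type, soft enolization gives the chelated Z-enolate and TiCl4-activated trioxane, acting as formaldehyde, adds on the face opposite the C4 benzyl group, which sets the 2R centre.

Step 3
Reactants: 5 (4S)-4-benzyl-3-[(2R)-2-(hydroxymethyl)pent-4-enoyl]-1,3-oxazolidin-2-one
Product: 6 methyl (2R)-2-(hydroxymethyl)pent-4-enoate
Conditions: MeMgBr, MeOH, CH2Cl2, 0 °C (MeOMgBr formed in the flask)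
Reagents that add atoms: methanol, CO (delivered as bromomagnesium methoxide, CO[Mg]Br)
Why: In this magnesium methoxide transesterification, magnesium chelated by the two imide carbonyls directs methoxide to the exocyclic acyl group under nearly neutral conditions, so the α-centre should not epimerize and retro-aldol loss of formaldehyde should be avoided.

Step 4
Reactants: 6 methyl (2R)-2-(hydroxymethyl)pent-4-enoate
Product: 8 (2R)-3-methyl-2-(prop-2-enyl)butane-1,3-diol, via ketone alkoxide 7 (not isolated)
Conditions: MeMgBr (4 equiv), THF, 0 °C to rt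
Reagents that add atoms: methylmagnesium bromide, C[Mg]Br
Why: Double Grignard addition to the ester, after deprotonation of the hydroxyl, gives the tertiary carbinol through the methyl ketone, which is consumed by fast addition before its α-centre can epimerize.

Step 5
Reactants: 8 (2R)-3-methyl-2-(prop-2-enyl)butane-1,3-diol
Product: 9 (5R)-2,2,4,4-tetramethyl-5-(prop-2-enyl)-1,3-dioxane
Conditions: Me2C(OMe)2, PPTS (cat.), CH2Cl2, rt
Reagents that add atoms: 2,2-dimethoxypropane, COC(C)(C)OC
Why: Acid-catalysed transketalization closes the six-membered acetonide across the primary and tertiary hydroxyls of the 1,3-diol, masking both for the ozonolysis and the palladium step.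

Step 6
Reactants: 9 (5R)-2,2,4,4-tetramethyl-5-(prop-2-enyl)-1,3-dioxane
Product: 11 2-[(5R)-2,2,4,4-tetramethyl-1,3-dioxan-5-yl]acetaldehyde, via ozonide 10 (not isolated)
Conditions: O3, CH2Cl2, −78 °C; then PPh3, −78 °C to rt
Reagents that add atoms: ozone, [O-][O+]=O
Why: Ozonolysis of the terminal alkene with reductive work-up gives the aldehyde one carbon shorter, the ketal is inert, and the stereocentre, now β to the carbonyl, cannot epimerize.

Step 7
Reactants: 12 5-bromo-2-chloroaniline; 13 tributyl(3-methylbut-2-enyl)stannane
Product: 14 2-chloro-5-(3-methylbut-2-enyl)aniline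
Conditions: Pd(PPh3)4 (5 mol%), DMF, 100 °C
Reagents that add atoms: none
Why: In this Stille coupling, Pd(PPh3)4 inserts into C–Br far faster than into C–Cl, and the allylpalladium intermediate should couple at its unsubstituted CH2 terminus to give the linear prenyl arene, leaving the free NH2 and the chlorine untouched.

Step 8
Reactants: 11 2-[(5R)-2,2,4,4-tetramethyl-1,3-dioxan-5-yl]acetaldehyde; 14 2-chloro-5-(3-methylbut-2-enyl)aniline
Product: 17 6-(3-methylbut-2-enyl)-3-[(5R)-2,2,4,4-tetramethyl-1,3-dioxan-5-yl]-1H-indole, via imine 15 (not isolated), via enamine 16 (not isolated)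
Conditions: Pd(OAc)2 (10 mol%), XPhos (20 mol%), KOAc, MgSO4, DMA, 120 °C
Reagents that add atoms: none
Why: The aniline nitrogen condenses with the aldehyde (N1–C2) to imine 15, which tautomerizes to enamine 16; zerovalent palladium, formed in the flask from Pd(OAc)2 and XPhos, inserts into the C–Cl bond, the enamine carbon is palladated to a six-membered azapalladacycle, reductive elimination forms C3–C3a and the 3H-indole tautomerizes to the aromatic indole. The closest known reaction type is the palladium-catalysed annulation of ortho-haloanilines with enolizable aldehydes to 2-unsubstituted 3-substituted indoles, which a bulky electron-rich biarylphosphine extends to ortho-chloroanilines. The one ring closed is the pyrrole ring of the indole, closed at C3–C3a in a formally 5-endo-trig mode onto the enamine double bond. No stereocentre is formed, and the existing one, on the carbon next to the enamine carbon, carries no acidic hydrogen and is not reached by imine–enamine tautomerism, so its R configuration should be retained. Regioselectivity is fixed by connectivity (the aldehyde carbon becomes C2, its neighbour C3, and chlorine para to prenyl places prenyl on C6), and chemoselectivity rests on the weak base KOAc, which keeps intermolecular C–N coupling of the aryl chloride slow, and on the intramolecular enamine arylation outrunning any Heck reaction at the trisubstituted prenyl alkene. MgSO4 takes up the water of condensation so that the acetonide should survive the acetic acid formed from KOAc.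

Step 9
Reactants: 17 6-(3-methylbut-2-enyl)-3-[(5R)-2,2,4,4-tetramethyl-1,3-dioxan-5-yl]-1H-indole
Product: 18 (2R)-3-methyl-2-[6-(3-methylbut-2-enyl)-1H-indol-3-yl]butane-1,3-diol
Conditions: PPTS (cat.), MeOH, rt
Reagents that add atoms: none
Why: Acid-catalysed transketalization to methanol removes the strained tetramethyl acetonide under conditions too mild to ionize the tertiary alcohol, protonate the prenyl alkene or dimerize the indole.

Step 10
Reactants: 18 (2R)-3-methyl-2-[6-(3-methylbut-2-enyl)-1H-indol-3-yl]butane-1,3-diol; 19 linoleic acid [(9Z,12Z)-octadeca-9,12-dienoic acid]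
Product: 21 (2R)-3-hydroxy-3-methyl-2-[6-(3-methylbut-2-enyl)-1H-indol-3-yl]butyl (9Z,12Z)-octadeca-9,12-dienoate, via O-acylisourea 20 (not isolated)
Conditions: EDC·HCl, DMAP (cat.), CH2Cl2, 0 °C to rt, under argon
Reagents that add atoms: none
Why: In this Steglich esterification, the acylpyridinium formed from the O-acylisourea should acylate only the unhindered primary hydroxyl, since the tertiary hydroxyl and the indole N–H do not react at 0 °C, and the neutral conditions leave the skipped Z,Z-diene unchanged.

**Compound list**
1 | (4S)-4-benzyl-1,3-oxazolidin-2-one | O=C1N[C@@H](Cc2ccccc2)CO1 | starting material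
2 | pent-4-enoyl chloride | C=CCCC(=O)Cl | starting material
3 | (4S)-4-benzyl-3-(pent-4-enoyl)-1,3-oxazolidin-2-one | C=CCCC(=O)N1[C@@H](Cc2ccccc2)COC1=O | intermediate
4 | trichlorotitanium (Z)-enolate of 3 (formed in the flask) | C=CC/C=C(\O[Ti](Cl)(Cl)Cl)N1[C@@H](Cc2ccccc2)COC1=O | intermediate
5 | (4S)-4-benzyl-3-[(2R)-2-(hydroxymethyl)pent-4-enoyl]-1,3-oxazolidin-2-one | C=CC[C@H](CO)C(=O)N1[C@@H](Cc2ccccc2)COC1=O | intermediate
6 | methyl (2R)-2-(hydroxymethyl)pent-4-enoate | C=CC[C@H](CO)C(=O)OC | intermediate
7 | (3R)-3-(hydroxymethyl)hex-5-en-2-one as its bromomagnesium alkoxide (formed in the flask) | C=CC[C@H](CO[Mg]Br)C(C)=O | intermediate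
8 | (2R)-3-methyl-2-(prop-2-enyl)butane-1,3-diol | C=CC[C@H](CO)C(C)(C)O | intermediate
9 | (5R)-2,2,4,4-tetramethyl-5-(prop-2-enyl)-1,3-dioxane | CC1(C)OC[C@@H](CC=C)C(C)(C)O1 | intermediate
10 | (5R)-2,2,4,4-tetramethyl-5-(1,2,4-trioxolan-3-ylmethyl)-1,3-dioxane, epimers at the trioxolane carbon (formed in the flask) | CC1(C)OC[C@@H](CC2OCOO2)C(C)(C)O1 | intermediate
11 | 2-[(5R)-2,2,4,4-tetramethyl-1,3-dioxan-5-yl]acetaldehyde | CC1(C)OC[C@@H](CC=O)C(C)(C)O1 | intermediate
12 | 5-bromo-2-chloroaniline | Nc1cc(Br)ccc1Cl | starting material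
13 | tributyl(3-methylbut-2-enyl)stannane | CCCC[Sn](CCCC)(CCCC)CC=C(C)C | starting material
14 | 2-chloro-5-(3-methylbut-2-enyl)aniline | Nc1cc(CC=C(C)C)ccc1Cl | intermediate
15 | (E)-N-[2-chloro-5-(3-methylbut-2-enyl)phenyl]-2-[(5R)-2,2,4,4-tetramethyl-1,3-dioxan-5-yl]ethanimine (formed in the flask) | CC1(C)OC[C@@H](C/C=N/c2cc(CC=C(C)C)ccc2Cl)C(C)(C)O1 | intermediate
16 | 2-chloro-5-(3-methylbut-2-enyl)-N-{(E)-2-[(5R)-2,2,4,4-tetramethyl-1,3-dioxan-5-yl]ethenyl}aniline (formed in the flask) | CC1(C)OC[C@@H](/C=C/Nc2cc(CC=C(C)C)ccc2Cl)C(C)(C)O1 | intermediate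
17 | 6-(3-methylbut-2-enyl)-3-[(5R)-2,2,4,4-tetramethyl-1,3-dioxan-5-yl]-1H-indole | CC1(C)OC[C@@H](c2c[nH]c3cc(CC=C(C)C)ccc23)C(C)(C)O1 | intermediate
18 | (2R)-3-methyl-2-[6-(3-methylbut-2-enyl)-1H-indol-3-yl]butane-1,3-diol | OC[C@@H](c1c[nH]c2cc(CC=C(C)C)ccc12)C(C)(C)O | intermediate
19 | linoleic acid, (9Z,12Z)-octadeca-9,12-dienoic acid | CCCCC/C=C\C/C=C\CCCCCCCC(=O)O | starting material
20 | 1-[3-(dimethylamino)propyl]-3-ethyl-O-[(9Z,12Z)-octadeca-9,12-dienoyl]isourea (formed in the flask) | CCCCC/C=C\C/C=C\CCCCCCCC(=O)OC(=NCC)NCCCN(C)C | intermediate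
21 | (2R)-3-hydroxy-3-methyl-2-[6-(3-methylbut-2-enyl)-1H-indol-3-yl]butyl (9Z,12Z)-octadeca-9,12-dienoate | CCCCC/C=C\C/C=C\CCCCCCCC(=O)OC[C@@H](c1c[nH]c2cc(CC=C(C)C)ccc12)C(C)(C)O | target

**Step count**
Total steps: 10. Longest linear sequence: 9 steps (steps 1 to 6, then 8, 9 and 10); step 7 is the one-step side branch.

**Steps most likely to fail**

Step 8 (key annulation). Oxidative addition into the electron-rich, amino-substituted C–Cl bond may be slow. Aldol self-condensation of the aldehyde, migration of the prenyl double bond into conjugation by palladium hydride, or acid-promoted loss of the acetonide could then overtake ring closure. The fallback sets out from aldehyde 11 and comes back at indole 17; it moves the ring closure to a carbon–iodine bond and postpones the prenylation. Aldehyde 11 would be heated with purchased 5-bromo-2-iodoaniline F1 under ligand-free conditions (Pd(OAc)2, DABCO, DMF, 85 °C), where only the C–I bond should react. Through imine F2 and enamine F3 this should give 6-bromo-3-[(5R)-2,2,4,4-tetramethyl-1,3-dioxan-5-yl]-1H-indole F4. Stille coupling of F4 with stannane 13 (Pd(PPh3)4, DMF, 100 °C) should then give 17, and step 7 would no longer be needed.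

Step 3 (removal of the auxiliary). Methoxide may attack the ring carbonyl of the oxazolidinone, the β-alkoxide may cyclize onto the carbamate, formaldehyde may be lost by retro-aldol cleavage, or the α-centre may epimerize. The fallback sets out from imide 5 and comes back at ester 6. Hydroperoxide hydrolysis (LiOH, H2O2, THF/H2O, 0 °C, then Na2SO3), which is selective for the exocyclic carbonyl, should give (2R)-2-(hydroxymethyl)pent-4-enoic acid F5. Methylation of the acid with TMSCHN2 (MeOH/toluene, rt) should then give 6.

Step 7 (prenylation). The prenyl group may be transferred through its substituted terminus to give the 1,1-dimethylallyl isomer, the stannane may be protodestannylated, and the isomers may be hard to separate. The fallback sets out from 5-bromo-2-chloroaniline 12 and comes back at aniline 14. Stille coupling with allyltributylstannane (Pd(PPh3)4, DMF, 100 °C), which has no regiochemical ambiguity, should give 2-chloro-5-(prop-2-enyl)aniline F6. Cross-metathesis of F6 with excess 2-methylbut-2-ene (second-generation Grubbs catalyst, CH2Cl2, 40 °C) should then turn the allyl group into prenyl and give 14.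

**Further compounds**
F1 | step 8 | 5-bromo-2-iodoaniline (purchased) | Nc1cc(Br)ccc1I
F2 | step 8 | (E)-N-(5-bromo-2-iodophenyl)-2-[(5R)-2,2,4,4-tetramethyl-1,3-dioxan-5-yl]ethanimine | CC1(C)OC[C@@H](C/C=N/c2cc(Br)ccc2I)C(C)(C)O1
F3 | step 8 | 5-bromo-2-iodo-N-{(E)-2-[(5R)-2,2,4,4-tetramethyl-1,3-dioxan-5-yl]ethenyl}aniline | CC1(C)OC[C@@H](/C=C/Nc2cc(Br)ccc2I)C(C)(C)O1
F4 | step 8 | 6-bromo-3-[(5R)-2,2,4,4-tetramethyl-1,3-dioxan-5-yl]-1H-indole | CC1(C)OC[C@@H](c2c[nH]c3cc(Br)ccc23)C(C)(C)O1
F5 | step 3 | (2R)-2-(hydroxymethyl)pent-4-enoic acid | C=CC[C@H](CO)C(=O)O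
F6 | step 7 | 2-chloro-5-(prop-2-enyl)aniline | Nc1cc(CC=C)ccc1Cl
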